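**Plan**

- Retrosynthesis: the C1–O–C6 oxirane is cut last (back to a C1=C6 alkene in a cyclohexa-1,3-diene), then the two benzoate C(=O)–O bonds, then the exocyclic C1–C7 bond together with the C1=C6 π bond (back to a C6 ketone with C4=C5 already in place), then the ring C–O bonds back to cyclohexa-1,4-diene.
- Forward: the carbocycle is present from the start. Cyclohexa-1,4-diene → meso monoepoxide → C2-symmetric trans-diol → bis-silyl ether → 4,5-dioxygenated cyclohex-2-enone → sulfonylhydrazone → hydroxymethylation/Shapiro elimination (C7 joined, diene formed) → desilylation → dibenzoylation → epoxidation. The oxirane is the only ring formed and it comes last.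
- Stereochemistry: C2 and C3 come from the catalyst-controlled hydrolysis of the meso epoxide. C1 and C6 come from the free C2 hydroxyl, which directs the final epoxidation to its own face. No other stereocentre has to be controlled.
- Enabling features: (i) C1 carries C7 and is bonded to C6, which lies one carbon from the C4=C5 bond, so C7–C1=C6–C5=C4 is the retron of an α′-hydroxymethylation/Shapiro sequence on a cyclohex-2-enone hydrazone. (ii) The trans C2/C3 diol makes the six-membered precursor C2-symmetric, so both allylic CH2 groups and both alkene faces are equivalent and the enone forms as one isomer.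

Key step: step 6

Remark: the enantiomer of the (salen)Co(III) catalyst in step 2 is assumed to be the one that gives the (1S,2S)-diol; this is to be confirmed on 3 before going on.
Remark: 5, 6, 10 and 11 (and F1, F9) form as epimers at one carbon that becomes sp2 in the same or a following operation; their SMILES leave that centre undefined. TBS = tert-butyldimethylsilyl.

Step 1
Reactants: 1 cyclohexa-1,4-diene
Product: 2 (1R,6S)-7-oxabicyclo[4.1.0]hept-3-ene (cis-fused, meso)
Conditions: mCPBA (0.9 equiv), CH2Cl2, 0 °C
Reagents that add atoms: mCPBA, O=C(OO)c1cccc(Cl)c1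
Why: Prilezhaev epoxidation of one of the two equivalent cis-alkenes with a deficit of peracid should give the cis-fused meso monoepoxide, so no stereochemical question arises yet.

Step 2
Reactants: 2 (1R,6S)-7-oxabicyclo[4.1.0]hept-3-ene
Product: 3 (1S,2S)-cyclohex-4-ene-1,2-diol
Conditions: H2O (1.2 equiv), oligomeric chiral (salen)Co(III) catalyst (0.5–1 mol %), MeCN, 4 °C → rt
Reagents that add atoms: water, O
Why: Enantioselective hydrolytic ring opening (desymmetrisation) of a meso epoxide: water attacks one of the two enantiotopic epoxide carbons with inversion, which sets both carbinol centres (future C2 and C3) as the trans-(1S,2S)-diol; recrystallisation of the diol should raise the ee.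

Step 3
Reactants: 3 (1S,2S)-cyclohex-4-ene-1,2-diol
Product: 4 (4S,5S)-4,5-bis[(tert-butyldimethylsilyl)oxy]cyclohex-1-ene
Conditions: TBSCl (2.5 equiv), imidazole, DMF, 40 °C
Reagents that add atoms: tert-butyldimethylsilyl chloride, CC(C)(C)[Si](C)(C)Cl
Why: Standard silyl ether formation on both hydroxyls keeps the C2 axis and installs groups that are poor β-leaving groups and inert to amide bases; no stereocentre is touched.

Step 4
Reactants: 4 (4S,5S)-4,5-bis[(tert-butyldimethylsilyl)oxy]cyclohex-1-ene
Product: 7 (4S,5S)-4,5-bis[(tert-butyldimethylsilyl)oxy]cyclohex-2-en-1-one, via allylic hydroperoxide 5 (not isolated), via allylic peracetate 6 (not isolated)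
Conditions: O2, hν (visible), tetraphenylporphyrin (cat.), Ac2O, pyridine, DMAP (cat.), CH2Cl2, rt
Reagents that add atoms: dioxygen (singlet oxygen formed in situ), O=O
Why: Schenck ene reaction of singlet oxygen, then acetylation of the allylic hydroperoxide and base-induced loss of acetate (Kornblum–DeLaMare-type elimination) in the same flask, should give the transposed enone; because of the C2 axis every ene pathway leads to the same enone, and the carbinol centre of 5 and 6 is lost again.

Step 5
Reactants: 7 (4S,5S)-4,5-bis[(tert-butyldimethylsilyl)oxy]cyclohex-2-en-1-one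
Product: 8 N′-[(1E,4S,5S)-4,5-bis[(tert-butyldimethylsilyl)oxy]cyclohex-2-en-1-ylidene]-2,4,6-triisopropylbenzenesulfonohydrazide
Conditions: 2,4,6-triisopropylbenzenesulfonohydrazide (1.05 equiv), THF, cat. HCl, rt
Reagents that add atoms: 2,4,6-triisopropylbenzenesulfonohydrazide, NNS(=O)(=O)c1c(C(C)C)cc(C(C)C)cc1C(C)C
Why: Acid-catalysed hydrazone formation should give mainly the E isomer, with the N–N bond syn to the ring CH2 and anti to the vinyl carbon, which is the geometry the syn-directed deprotonation of step 6 needs; C4 and C5 are unaffected.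

Step 6
Reactants: 8 N′-[(1E,4S,5S)-4,5-bis[(tert-butyldimethylsilyl)oxy]cyclohex-2-en-1-ylidene]-2,4,6-triisopropylbenzenesulfonohydrazide; 9 formaldehyde
Product: 13 [(5S,6S)-5,6-bis[(tert-butyldimethylsilyl)oxy]cyclohexa-1,3-dien-1-yl]methanol, via hydrazone dianion 10 (not isolated), via hydroxymethylated hydrazone dilithium salt 11 (not isolated), via dienyllithium alkoxide 12 (not isolated)
Conditions: LDA (2.1 equiv), THF, −78 °C; monomeric CH2O in THF (1.1 equiv), −78 °C; LDA (1.3 equiv), −78 → 0 °C; H2O
Reagents that add atoms: none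
Why: Deprotonation of the E-hydrazone at N–H and then at the syn ring CH2 (C6 of 8, the future C1) gives an aza-enolate dianion that attacks formaldehyde at carbon and so forms the new C–C bond; a further equivalent of base removes the remaining hydrogen at that carbon, sulfinate and N2 are lost, and the ring vinyllithium is protonated, so the former C=N carbon ends as the CH of a new ring C=C conjugated with the existing one (Shapiro reaction). The closest known reaction types are the Shapiro elimination of enone arenesulfonylhydrazones to conjugated dienes and the trapping of hydrazone dianions with aldehydes before that elimination. No ring is closed and no stereocentre is created: the hydroxymethyl-bearing carbon of 11 forms as two epimers that converge when it becomes sp2, and the two silyloxy centres are not touched. The selectivity needed is deprotonation at the ring CH2 and not at the γ-carbon, C- and not N-attack on formaldehyde, and Shapiro elimination in place of β-elimination of silanolate; the first is secured because the CH2 is the only sp3 α-position and lies syn to the sulfonamide anion, the second by the higher nucleophilicity of the carbon terminus, the third by the poor leaving ability of OTBS between −78 and 0 °C. The step thus delivers the full C7 skeleton as the 2-(hydroxymethyl)-1,3-diene that the closing hydroxyl-directed epoxidation requires.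

Step 7
Reactants: 13 [(5S,6S)-5,6-bis[(tert-butyldimethylsilyl)oxy]cyclohexa-1,3-dien-1-yl]methanol
Product: 14 (1S,2S)-3-(hydroxymethyl)cyclohexa-3,5-diene-1,2-diol
Conditions: TBAF (2.4 equiv), THF, 0 °C → rt
Reagents that add atoms: none
Why: Fluoride-mediated silyl ether cleavage under non-acidic conditions should spare the acid-sensitive trans-dihydrodiol diene; no stereocentre is touched.

Step 8
Reactants: 14 (1S,2S)-3-(hydroxymethyl)cyclohexa-3,5-diene-1,2-diol
Product: 15 [(5S,6S)-5-(benzoyloxy)-6-hydroxycyclohexa-1,3-dien-1-yl]methyl benzoate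
Conditions: BzCl (2.05 equiv), pyridine, CH2Cl2, −40 → −20 °C
Reagents that add atoms: benzoyl chloride, O=C(Cl)c1ccccc1
Why: Kinetically controlled esterification should take the primary allylic hydroxyl first and then the less hindered secondary hydroxyl (the one next to the unsubstituted CH=, future C3), leaving the hydroxyl next to the substituted ring carbon (future C2) free; only O–H bonds react, so configuration is retained.

Step 9
Reactants: 15 [(5S,6S)-5-(benzoyloxy)-6-hydroxycyclohexa-1,3-dien-1-yl]methyl benzoate
Product: 16 (−)-pipoxide, [(1R,2R,3S,6S)-3-(benzoyloxy)-2-hydroxy-7-oxabicyclo[4.1.0]hept-4-en-1-yl]methyl benzoate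
Conditions: VO(acac)2 (2 mol %), t-BuOOH (1.2 equiv), CH2Cl2, 0 °C
Reagents that add atoms: tert-butyl hydroperoxide, CC(C)(C)OO
Why: Vanadium-catalysed hydroxyl-directed epoxidation of the allylic alcohol: the free hydroxyl binds the vanadium peroxide and delivers oxygen to the adjacent trisubstituted ring alkene on its own face, which sets both oxirane carbons cis to that hydroxyl (C1 R, C6 S) and should leave the other, benzoate-flanked alkene untouched.

**Compound list**

1 | cyclohexa-1,4-diene | C1=CCC=CC1 | starting material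
2 | (1R,6S)-7-oxabicyclo[4.1.0]hept-3-ene (meso) | C1C=CC[C@H]2O[C@@H]12 | intermediate
3 | (1S,2S)-cyclohex-4-ene-1,2-diol | C1C=CC[C@H](O)[C@H]1O | intermediate
4 | (4S,5S)-4,5-bis[(tert-butyldimethylsilyl)oxy]cyclohex-1-ene | C1C=CC[C@H](O[Si](C)(C)C(C)(C)C)[C@H]1O[Si](C)(C)C(C)(C)C | intermediate
5 | (4S,5S)-4,5-bis[(tert-butyldimethylsilyl)oxy]cyclohex-2-en-1-yl hydroperoxide (both C1 epimers) | C1C(OO)C=C[C@H](O[Si](C)(C)C(C)(C)C)[C@H]1O[Si](C)(C)C(C)(C)C | intermediate
6 | (4S,5S)-4,5-bis[(tert-butyldimethylsilyl)oxy]cyclohex-2-en-1-yl peracetate (both C1 epimers) | C1C(OOC(C)=O)C=C[C@H](O[Si](C)(C)C(C)(C)C)[C@H]1O[Si](C)(C)C(C)(C)C | intermediate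
7 | (4S,5S)-4,5-bis[(tert-butyldimethylsilyl)oxy]cyclohex-2-en-1-one | C1C(=O)C=C[C@H](O[Si](C)(C)C(C)(C)C)[C@H]1O[Si](C)(C)C(C)(C)C | intermediate
8 | N′-[(1E,4S,5S)-4,5-bis[(tert-butyldimethylsilyl)oxy]cyclohex-2-en-1-ylidene]-2,4,6-triisopropylbenzenesulfonohydrazide | C1/C(=N\NS(=O)(=O)c2c(C(C)C)cc(C(C)C)cc2C(C)C)C=C[C@H](O[Si](C)(C)C(C)(C)C)[C@H]1O[Si](C)(C)C(C)(C)C | intermediate
9 | formaldehyde (monomer, from cracked paraformaldehyde) | C=O | starting material
10 | dianion of 8, drawn as the N,C6-dilithio form | [Li]C1/C(=N\N([Li])S(=O)(=O)c2c(C(C)C)cc(C(C)C)cc2C(C)C)C=C[C@H](O[Si](C)(C)C(C)(C)C)[C@H]1O[Si](C)(C)C(C)(C)C | intermediate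
11 | N,O-dilithium salt of the 6-(hydroxymethyl) derivative of 8 (both C6 epimers) | [Li]OCC1/C(=N\N([Li])S(=O)(=O)c2c(C(C)C)cc(C(C)C)cc2C(C)C)C=C[C@H](O[Si](C)(C)C(C)(C)C)[C@H]1O[Si](C)(C)C(C)(C)C | intermediate
12 | lithium [(5S,6S)-5,6-bis[(tert-butyldimethylsilyl)oxy]-2-lithiocyclohexa-1,3-dien-1-yl]methanolate | [Li]OCC1=C([Li])C=C[C@H](O[Si](C)(C)C(C)(C)C)[C@H]1O[Si](C)(C)C(C)(C)C | intermediate
13 | [(5S,6S)-5,6-bis[(tert-butyldimethylsilyl)oxy]cyclohexa-1,3-dien-1-yl]methanol | OCC1=CC=C[C@H](O[Si](C)(C)C(C)(C)C)[C@H]1O[Si](C)(C)C(C)(C)C | intermediate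
14 | (1S,2S)-3-(hydroxymethyl)cyclohexa-3,5-diene-1,2-diol | OCC1=CC=C[C@H](O)[C@H]1O | intermediate
15 | [(5S,6S)-5-(benzoyloxy)-6-hydroxycyclohexa-1,3-dien-1-yl]methyl benzoate | O=C(OCC1=CC=C[C@H](OC(=O)c2ccccc2)[C@H]1O)c1ccccc1 | intermediate
16 | (−)-pipoxide, [(1R,2R,3S,6S)-3-(benzoyloxy)-2-hydroxy-7-oxabicyclo[4.1.0]hept-4-en-1-yl]methyl benzoate | O=C(OC[C@]12O[C@H]1C=C[C@H](OC(=O)c1ccccc1)[C@H]2O)c1ccccc1 | target

**Step count**

Total: 9 steps. Longest linear sequence: 9 steps (the route is linear).

**Steps most likely to fail**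

Step 6. The aza-enolate may lose silanolate by β-elimination, the second deprotonation at the now tertiary carbon may be slow, or the base may attack the γ-position, so the diene would form in low amount. The fallback sets out from 7 and returns at 14. Kinetic enolisation of 7 at the ring CH2 (LDA, THF, −78 °C) and aldol addition to monomeric formaldehyde should give the hydroxymethyl ketone F1. Silylation (TBSCl, imidazole, DMF) gives the tris-silyl ketone F2. Enolisation toward the substituted carbon and O-sulfonylation (KHMDS, PhNTf2, THF, −78 °C) gives the dienyl triflate F3. Palladium-catalysed formate reduction (Pd(OAc)2, PPh3, Bu3N, HCO2H, DMF, 60 °C) replaces the triflate by hydrogen and gives the tris-silyl diene F4. TBAF in THF then removes all three silyl groups and gives 14.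

Step 8. Acylation may not distinguish the two secondary hydroxyls well enough, or may go on to the tribenzoate. The fallback sets out from 14 and returns at 15. 2-Methoxypropene with catalytic PPTS (DMF, 0 °C) should tie the primary hydroxyl and the neighbouring secondary hydroxyl into the six-membered acetonide F5; the trans-1,2-diol cannot form an unstrained five-membered acetal. Benzoylation of the only free hydroxyl (BzCl, pyridine, DMAP) gives the acetonide benzoate F6. Mild hydrolysis (80% aqueous AcOH, 0 °C) gives the diol monobenzoate F7. Primary-selective benzoylation (BzCl 1.05 equiv, 2,4,6-collidine, CH2Cl2, −40 °C) then gives 15.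

Step 4. The ene reaction of singlet oxygen with an unactivated cis-disubstituted cyclohexene may be too slow, with sensitiser bleaching and side oxidation taking over. The fallback sets out from 4 and returns at 7. Epoxidation (mCPBA, CH2Cl2, 0 °C) gives the single epoxide F8, the two alkene faces being equivalent. Base-promoted isomerisation of the epoxide (LiNEt2, Et2O, reflux) gives the transposed allylic alcohol F9, whichever CH2 is deprotonated. Oxidation with Dess–Martin periodinane (CH2Cl2, rt) gives 7.

**Further compounds**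

F1 | step 6 | (4S,5S)-4,5-bis[(tert-butyldimethylsilyl)oxy]-6-(hydroxymethyl)cyclohex-2-en-1-one (both C6 epimers) | OCC1C(=O)C=C[C@H](O[Si](C)(C)C(C)(C)C)[C@H]1O[Si](C)(C)C(C)(C)C
F2 | step 6 | (4S,5S)-4,5-bis[(tert-butyldimethylsilyl)oxy]-6-{[(tert-butyldimethylsilyl)oxy]methyl}cyclohex-2-en-1-one (both C6 epimers) | CC(C)(C)[Si](C)(C)OCC1C(=O)C=C[C@H](O[Si](C)(C)C(C)(C)C)[C@H]1O[Si](C)(C)C(C)(C)C
F3 | step 6 | (5S,6S)-5,6-bis[(tert-butyldimethylsilyl)oxy]-1-{[(tert-butyldimethylsilyl)oxy]methyl}cyclohexa-1,3-dien-2-yl trifluoromethanesulfonate | CC(C)(C)[Si](C)(C)OCC1=C(OS(=O)(=O)C(F)(F)F)C=C[C@H](O[Si](C)(C)C(C)(C)C)[C@H]1O[Si](C)(C)C(C)(C)C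
F4 | step 6 | tert-butyl{[(5S,6S)-5,6-bis[(tert-butyldimethylsilyl)oxy]cyclohexa-1,3-dien-1-yl]methoxy}dimethylsilane | CC(C)(C)[Si](C)(C)OCC1=CC=C[C@H](O[Si](C)(C)C(C)(C)C)[C@H]1O[Si](C)(C)C(C)(C)C
F5 | step 8 | (8S,8aS)-2,2-dimethyl-8,8a-dihydro-4H-1,3-benzodioxin-8-ol | CC1(C)OCC2=CC=C[C@H](O)[C@H]2O1
F6 | step 8 | (8S,8aS)-2,2-dimethyl-8,8a-dihydro-4H-1,3-benzodioxin-8-yl benzoate | CC1(C)OCC2=CC=C[C@H](OC(=O)c3ccccc3)[C@H]2O1
F7 | step 8 | (1S,6S)-6-hydroxy-5-(hydroxymethyl)cyclohexa-2,4-dien-1-yl benzoate | OCC1=CC=C[C@H](OC(=O)c2ccccc2)[C@H]1O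
F8 | step 4 | (3S,4S)-3,4-bis[(tert-butyldimethylsilyl)oxy]-7-oxabicyclo[4.1.0]heptane (cis-fused) | C1[C@H]2O[C@H]2C[C@H](O[Si](C)(C)C(C)(C)C)[C@H]1O[Si](C)(C)C(C)(C)C
F9 | step 4 | (4S,5S)-4,5-bis[(tert-butyldimethylsilyl)oxy]cyclohex-2-en-1-ol (both C1 epimers) | C1C(O)C=C[C@H](O[Si](C)(C)C(C)(C)C)[C@H]1O[Si](C)(C)C(C)(C)C
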